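**Plan**

- Retrosynthesis cuts, in this order: the two C–O bonds at the spiro ketal carbon (cage hydroxy acid plus chromene hydroxyquinone); the prenyl C=C on the cage (metathesis of an allyl group); the tetrahydrofuran O–C bond together with the C–allyl bond at the carbon next to the bridging ketone; the two C–C bonds of the bicyclo[2.2.2]octene (cyclohexadiene plus propiolate); the ring C–isopropenyl bond.
- Enabling feature: the cage carbon lying between the bridging ketone and the oxygenated bridgehead carries both the ether oxygen of the dimethyltetrahydrofuran and a CH2–CH=C chain. That is the imprint of an O-allyl oxonium ylide formed at a diazo ketone carbon and relaxed by a [2,3] shift.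
- Forward: dearomatised phenol, then a cyclohexenone with one stereocentre, then a 1,4-bis(silyloxy)-2-methoxycyclohexadiene; Diels–Alder closes the bicyclo[2.2.2]octene; hydration, O-allylation and diazo transfer follow; the carbenoid step closes the tetrahydrofuran; metathesis gives the prenyl acid. The pyranoquinone is built separately from 2,6-dimethoxybenzoquinone; ester union, and the dioxinone spiro ring closes last.
- Stereochemistry: one stereocentre from a rhodium/(S)-BINAP conjugate addition steers the cycloaddition face and so both bridgeheads; the cage geometry dictates the quaternary ether carbon; the spiro carbon and its CH(prenyl) neighbour are set in the final ring closure.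

Key step: step 9

Assumption: the natural configuration at the spiro ketal carbon and at the adjacent CH(prenyl) carbon (α to a ketone, hence epimerisable) is taken to be the thermodynamically preferred one, so that the reversible closure in step 17 can converge on it.

Bicyclic intermediates are numbered as bicyclo[2.2.2]oct-2-ene-2-carboxylates: C1 and C4 are the bridgeheads, C5 is the ketone, C6 the carbon next to it, C7 carries the side chain.

**Step 1**
Reactants: 1 2,4-dimethoxyphenol
Product: 2 2,4,4-trimethoxycyclohexa-2,5-dien-1-one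
Conditions: PhI(OAc)2, MeOH, 0 °C
Reagents that add atoms: methanol, CO
Why: Hypervalent-iodine oxidative dearomatisation of a para-methoxyphenol in methanol traps the phenoxenium ion at the para carbon as the quinone monoketal, leaving two electronically different enone arms.

**Step 2**
Reactants: 2 2,4,4-trimethoxycyclohexa-2,5-dien-1-one; 3 isopropenylboronic acid pinacol ester
Product: 4 (5S)-2,4,4-trimethoxy-5-(prop-1-en-2-yl)cyclohex-2-en-1-one
Conditions: [Rh(cod)OH]2 (2.5 mol %), (S)-BINAP (6 mol %), KOH (0.3 equiv), 1,4-dioxane/H2O 10:1, 35 °C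
Reagents that add atoms: none
Why: Hayashi–Miyaura asymmetric 1,4-addition should take place at the unsubstituted enone (the methoxy-bearing double bond is trisubstituted and electron-richer), and the (S)-ligand is chosen because it delivers the organic group to the enone face that corresponds to (S)-3-substituted cyclohexanones, which here is (5S).

**Step 3**
Reactants: 4 (5S)-2,4,4-trimethoxy-5-(prop-1-en-2-yl)cyclohex-2-en-1-one
Product: 5 (5S)-2-methoxy-5-(prop-1-en-2-yl)cyclohex-2-ene-1,4-dione
Conditions: SiO2, 10% aq. oxalic acid, CH2Cl2, 0 °C; filtered and used at once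
Reagents that add atoms: water, O
Why: The ketal is allylic to an enol ether, so acetal hydrolysis should proceed under very weak acid and at a temperature where the enedione does not yet enolise towards the hydroquinone or move the side-chain alkene into conjugation.

**Step 4**
Reactants: 5 (5S)-2-methoxy-5-(prop-1-en-2-yl)cyclohex-2-ene-1,4-dione
Product: 7 (5S)-2-methoxy-5-(prop-1-en-2-yl)-1,4-bis(triethylsilyloxy)cyclohexa-1,3-diene, via dilithium dienediolate 6 (not isolated)
Conditions: lithium naphthalenide (2.05 equiv, stock solution), THF, −78 °C, 5 added to the reductant; then Et3SiOTf (2.3 equiv), Et3N, −78 to 0 °C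
Reagents that add atoms: triethylsilyl trifluoromethanesulfonate, CC[Si](CC)(CC)OS(=O)(=O)C(F)(F)F
Why: Dissolving-metal reductive silylation, as used for quinones and enediones: two-electron reduction gives the dienediolate regiospecifically on the C2–C3 side and O-silylation fixes both enol ethers without any deprotonation at C5, which keeps its configuration.

**Step 5**
Reactants: 7 (5S)-2-methoxy-5-(prop-1-en-2-yl)-1,4-bis(triethylsilyloxy)cyclohexa-1,3-diene; 8 methyl propiolate
Product: 10 methyl (1S,4R,7S)-5-oxo-7-(prop-1-en-2-yl)-1,4-bis(triethylsilyloxy)bicyclo[2.2.2]oct-2-ene-2-carboxylate, via cycloadduct 9 (not isolated)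
Conditions: methyl propiolate (3 equiv), toluene, 45 °C (not above 50 °C); then 0.5 M aq. HCl, THF, 0 °C
Reagents that add atoms: water, O
Why: Diels–Alder reaction in which the 2-methoxy group makes C1 the nucleophilic terminus (bond to the propiolate CH, ester carbon to C4) and the dienophile approaches anti to the C5 substituent, which thereby ends syn to the enol ether bridge and fixes both bridgeheads; brief mild acid then hydrolyses the methyl enol ether to the C5 ketone, and the low temperature is meant to avoid Alder–Rickert loss of the saturated bridge.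

**Step 6**
Reactants: 10 methyl (1S,4R,7S)-5-oxo-7-(prop-1-en-2-yl)-1,4-bis(triethylsilyloxy)bicyclo[2.2.2]oct-2-ene-2-carboxylate
Product: 11 methyl (1S,4R,7S)-7-(2-hydroxypropan-2-yl)-5-oxo-1,4-bis(triethylsilyloxy)bicyclo[2.2.2]oct-2-ene-2-carboxylate
Conditions: Co(acac)2 (20 mol %), PhSiH3, O2 (1 atm), THF, rt
Reagents that add atoms: dioxygen, O=O
Why: Mukaiyama hydration (hydrogen-atom transfer, then oxygen capture) should add water in the Markovnikov sense to the exposed 1,1-disubstituted alkene well before the trisubstituted, conjugated bridge alkene reacts.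

**Step 7**
Reactants: 11 methyl (1S,4R,7S)-7-(2-hydroxypropan-2-yl)-5-oxo-1,4-bis(triethylsilyloxy)bicyclo[2.2.2]oct-2-ene-2-carboxylate; 12 allyl 2,2,2-trichloroacetimidate
Product: 13 methyl (1S,4R,7S)-7-[2-(allyloxy)propan-2-yl]-5-oxo-1,4-bis(triethylsilyloxy)bicyclo[2.2.2]oct-2-ene-2-carboxylate
Conditions: 12 (3 equiv), TfOH (5 mol %), CH2Cl2/cyclohexane 1:2, 0 °C to rt
Reagents that add atoms: none
Why: Acid-catalysed trichloroacetimidate O-alkylation etherifies hindered tertiary alcohols without base, so the enolisable ketone is untouched and the 1,3-related bridgehead silyl ether cannot migrate through an alkoxide.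

**Step 8**
Reactants: 13 methyl (1S,4R,7S)-7-[2-(allyloxy)propan-2-yl]-5-oxo-1,4-bis(triethylsilyloxy)bicyclo[2.2.2]oct-2-ene-2-carboxylate
Product: 15 methyl (1S,4R,7S)-7-[2-(allyloxy)propan-2-yl]-6-diazo-5-oxo-1,4-bis(triethylsilyloxy)bicyclo[2.2.2]oct-2-ene-2-carboxylate, via trifluoroacetyl ketone 14 (not isolated)
Conditions: LiHMDS, THF, −78 °C; CF3CO2CH2CF3; aq. HCl work-up; then MsN3, Et3N, H2O, MeCN, rt
Reagents that add atoms: methanesulfonyl azide, CS(=O)(=O)N=[N+]=[N-]
Why: Deacylative Regitz diazo transfer: the ketone can enolise only towards C6 (C4 is a bridgehead), the C6 trifluoroacetyl ketone is activated enough to accept the diazo group from mesyl azide, and the trifluoroacetyl group is lost in the same operation.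

**Step 9**
Reactants: 15 methyl (1S,4R,7S)-7-[2-(allyloxy)propan-2-yl]-6-diazo-5-oxo-1,4-bis(triethylsilyloxy)bicyclo[2.2.2]oct-2-ene-2-carboxylate
Product: 17 allyl cage ester (tetrahydrofuran closed from the side-chain oxygen to C6; allyl on C6; 1S,4R,6R,7S), via oxonium ylide 16 (not isolated)
Conditions: Rh2(OAc)4 (2 mol %), CH2Cl2, rt, slow addition of 15
Reagents that add atoms: none
Why: Rh2(OAc)4 should expel N2 from the diazo ketone to give an electrophilic rhodium carbene at C6, which is captured by a lone pair of the tertiary allyl ether oxygen held syn over the keto bridge; the resulting five-membered oxonium ylide 16 then undergoes a concerted [2,3]-sigmatropic shift that moves the allyl group from oxygen to C6. The closest known reaction type is the rhodium- or copper-carbenoid cyclisation of diazo ketones bearing allyl ethers to 2-allyltetrahydrofurans through oxonium ylides. The tetrahydrofuran closes by O–C bond formation in a five-membered exo mode (the Rh=C bond lies outside the forming ring) and can only be cis-fused to the bicycle. The new fully substituted stereocentre is dictated by the cage: oxygen must take the C6 position that faces the C7 side chain, so the allyl group arrives at the remaining position, on the side of the ester-bearing alkene bridge. The step needs ylide formation to outrun C–H insertion, carbonyl-ylide formation at the ester and cyclopropanation; the carbene has no β-hydrogen, the ether oxygen is the most Lewis-basic atom within five-ring reach (the conjugated ester carbonyl is less basic), and the allyl alkene is too remote for cyclopropanation.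

**Step 10**
Reactants: 17 allyl cage ester; 18 2-methyl-2-butene
Product: 19 prenyl cage ester (as 17 with C6-CH2CH=CMe2)
Conditions: 2-methyl-2-butene (excess), second-generation Grubbs catalyst (5 mol %), CH2Cl2, 40 °C
Reagents that add atoms: none
Why: Olefin cross-metathesis of a monosubstituted allyl group with excess 2-methyl-2-butene gives the prenyl alkene, while the conjugated trisubstituted bridge alkene should not engage the ruthenium carbene.

**Step 11**
Reactants: 19 prenyl cage ester
Product: 20 prenyl cage acid
Conditions: LiOH·H2O, THF/MeOH/H2O, 40 °C; then 1 M HCl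
Reagents that add atoms: lithium hydroxide, [Li+].[OH-]
Why: Saponification is safe here because the ketone has no α-hydrogen and the β-oxygen at the bridgehead is still silylated, which excludes enolisation and retro-aldol cleavage.

**Step 12**
Reactants: 21 2,6-dimethoxy-1,4-benzoquinone
Product: 22 2-hydroxy-6-methoxy-1,4-benzoquinone
Conditions: NaOH (1.05 equiv), H2O/THF, 0 °C; then 1 M HCl
Reagents that add atoms: sodium hydroxide, [Na+].[OH-]
Why: Addition–elimination of hydroxide at one methoxy-bearing carbon (vinylogous ester hydrolysis) should stop after one exchange because the hydroxyquinone anion is deactivated towards a second attack.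

**Step 13**
Reactants: 22 2-hydroxy-6-methoxy-1,4-benzoquinone; 23 3-methylbut-2-enal
Product: 24 7-methoxy-2,2-dimethyl-2H-chromene-5,8-dione
Conditions: ethylenediammonium diacetate (10 mol %), toluene, 80 °C
Reagents that add atoms: none
Why: Formal [3+3] annulation: Knoevenagel condensation at the nucleophilic carbon beside the hydroxyl, then oxa-6π electrocyclisation of the 1-oxatriene onto the hydroxyl oxygen, as known for hydroxyquinones and enals.

**Step 14**
Reactants: 24 7-methoxy-2,2-dimethyl-2H-chromene-5,8-dione; 25 tributyl(3-methylbut-2-en-1-yl)stannane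
Product: 27 7-methoxy-2,2-dimethyl-6-(3-methylbut-2-en-1-yl)-2H-chromene-5,8-dione, via prenyl hydroquinone 26 (not isolated)
Conditions: BF3·OEt2, CH2Cl2, −78 °C; then Ag2O, Et2O, rt
Reagents that add atoms: none
Why: Lewis acid-mediated allylation of a quinone with an allylstannane (carbonyl addition with allyl inversion, then [3,3] shift to the only free ring carbon, which returns the linear prenyl group), followed by re-oxidation of the hydroquinone.

**Step 15**
Reactants: 27 7-methoxy-2,2-dimethyl-6-(3-methylbut-2-en-1-yl)-2H-chromene-5,8-dione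
Product: 28 7-hydroxy-2,2-dimethyl-6-(3-methylbut-2-en-1-yl)-2H-chromene-5,8-dione
Conditions: LiOH, THF/H2O, 0 °C to rt; then 1 M HCl
Reagents that add atoms: lithium hydroxide, [Li+].[OH-]
Why: Vinylogous ester saponification at C7 gives the acidic hydroxyquinone as its salt, and any opening of the pyran enol ether is reversible by ring closure.

**Step 16**
Reactants: 20 prenyl cage acid; 28 7-hydroxy-2,2-dimethyl-6-(3-methylbut-2-en-1-yl)-2H-chromene-5,8-dione
Product: 30 quinonyl ester (acyl group of 20 on the C7 oxygen of 28), via acid chloride 29 (not isolated)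
Conditions: 1-chloro-N,N,2-trimethylprop-1-en-1-amine, CH2Cl2, 0 °C to rt; then 28, Et3N, DMAP (cat.), 0 °C
Reagents that add atoms: none
Why: O-Acylation of a hydroxyquinone (a vinylogous acid) with an acid chloride made under neutral conditions is the usual route to acyloxyquinones, and both cage hydroxyls are still silylated so no other nucleophile competes.

**Step 17**
Reactants: 30 quinonyl ester
Product: 32 CNP0222516.1 (target), via seco diol 31 (not isolated)
Conditions: HF·pyridine, pyridine, THF, 0 °C to rt; then camphorsulfonic acid (10 mol %), CH2Cl2, rt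
Reagents that add atoms: none
Why: Proposed new method: fluoride removes both triethylsilyl groups, and the freed bridgehead hydroxyl, six atoms from the acyloxy-bearing quinone carbon (β to the C5 carbonyl), is expected to add to it in a 6-exo-trig oxa-Michael sense; ketonisation of the enol then gives the spiro ketal-lactone and the CH(prenyl) centre, both expected to settle at the more stable arrangement under the acid-equilibrating conditions; the closest known reactions are intramolecular oxa-Michael additions of alcohols to quinones and acid-catalysed ketalisation of β-oxygenated enones.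

**Compound list**

1 | 2,4-dimethoxyphenol | COc1ccc(O)c(OC)c1 | starting material
2 | 2,4,4-trimethoxycyclohexa-2,5-dien-1-one | COC1=CC(OC)(OC)C=CC1=O | intermediate
3 | isopropenylboronic acid pinacol ester | CC(=C)B1OC(C)(C)C(C)(C)O1 | starting material
4 | (5S)-2,4,4-trimethoxy-5-(prop-1-en-2-yl)cyclohex-2-en-1-one | C1[C@@H](C(C)=C)C(OC)(OC)C=C(OC)C1=O | intermediate
5 | (5S)-2-methoxy-5-(prop-1-en-2-yl)cyclohex-2-ene-1,4-dione | C1[C@@H](C(C)=C)C(=O)C=C(OC)C1=O | intermediate
6 | dilithium (5S)-2-methoxy-5-(prop-1-en-2-yl)cyclohexa-1,3-diene-1,4-diolate | [Li+].[Li+].C1[C@@H](C(C)=C)C([O-])=CC(OC)=C1[O-] | intermediate (not isolated)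
7 | (5S)-2-methoxy-5-(prop-1-en-2-yl)-1,4-bis(triethylsilyloxy)cyclohexa-1,3-diene | C1[C@@H](C(C)=C)C(O[Si](CC)(CC)CC)=CC(OC)=C1O[Si](CC)(CC)CC | intermediate
8 | methyl propiolate | C#CC(=O)OC | starting material
9 | methyl (1R,4R,7S)-5-methoxy-7-(prop-1-en-2-yl)-1,4-bis(triethylsilyloxy)bicyclo[2.2.2]octa-2,5-diene-2-carboxylate | COC(=O)C1=C[C@]2(O[Si](CC)(CC)CC)C[C@@H](C(C)=C)[C@@]1(O[Si](CC)(CC)CC)C=C2OC | intermediate (not isolated)
10 | methyl (1S,4R,7S)-5-oxo-7-(prop-1-en-2-yl)-1,4-bis(triethylsilyloxy)bicyclo[2.2.2]oct-2-ene-2-carboxylate; side chain syn to the keto bridge | COC(=O)C1=C[C@]2(O[Si](CC)(CC)CC)C[C@@H](C(C)=C)[C@@]1(O[Si](CC)(CC)CC)CC2=O | intermediate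
11 | methyl (1S,4R,7S)-7-(2-hydroxypropan-2-yl)-5-oxo-1,4-bis(triethylsilyloxy)bicyclo[2.2.2]oct-2-ene-2-carboxylate | COC(=O)C1=C[C@]2(O[Si](CC)(CC)CC)C[C@@H](C(C)(C)O)[C@@]1(O[Si](CC)(CC)CC)CC2=O | intermediate
12 | allyl 2,2,2-trichloroacetimidate | C=CCOC(=N)C(Cl)(Cl)Cl | starting material
13 | methyl (1S,4R,7S)-7-[2-(allyloxy)propan-2-yl]-5-oxo-1,4-bis(triethylsilyloxy)bicyclo[2.2.2]oct-2-ene-2-carboxylate | COC(=O)C1=C[C@]2(O[Si](CC)(CC)CC)C[C@@H](C(C)(C)OCC=C)[C@@]1(O[Si](CC)(CC)CC)CC2=O | intermediate
14 | 6-trifluoroacetyl derivative of 13 (C6 configuration undefined, largely enolised) | COC(=O)C1=C[C@]2(O[Si](CC)(CC)CC)C[C@@H](C(C)(C)OCC=C)[C@@]1(O[Si](CC)(CC)CC)C(C(=O)C(F)(F)F)C2=O | intermediate (not isolated)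
15 | methyl (1S,4R,7S)-7-[2-(allyloxy)propan-2-yl]-6-diazo-5-oxo-1,4-bis(triethylsilyloxy)bicyclo[2.2.2]oct-2-ene-2-carboxylate | COC(=O)C1=C[C@]2(O[Si](CC)(CC)CC)C[C@@H](C(C)(C)OCC=C)[C@@]1(O[Si](CC)(CC)CC)C(=[N+]=[N-])C2=O | intermediate (key-step precursor)
16 | cyclic O-allyl oxonium ylide, drawn as the C6=C5 enolate | COC(=O)C1=C[C@]2(O[Si](CC)(CC)CC)C[C@H]3C(C)(C)[O+](CC=C)C(=C2[O-])[C@@]13O[Si](CC)(CC)CC | intermediate (not isolated)
17 | allyl cage ester: 2,2-dimethyltetrahydrofuran fused across C6–C1–C7 of the bicyclooctenone, allyl on C6 (1S,4R,6R,7S in the numbering of 15) | COC(=O)C1=C[C@]2(O[Si](CC)(CC)CC)C[C@H]3C(C)(C)O[C@@](CC=C)(C2=O)[C@@]13O[Si](CC)(CC)CC | intermediate (key-step product)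
18 | 2-methyl-2-butene | CC=C(C)C | starting material
19 | prenyl cage ester (as 17, prenyl on C6) | COC(=O)C1=C[C@]2(O[Si](CC)(CC)CC)C[C@H]3C(C)(C)O[C@@](CC=C(C)C)(C2=O)[C@@]13O[Si](CC)(CC)CC | intermediate
20 | prenyl cage acid (as 19, CO2H) | OC(=O)C1=C[C@]2(O[Si](CC)(CC)CC)C[C@H]3C(C)(C)O[C@@](CC=C(C)C)(C2=O)[C@@]13O[Si](CC)(CC)CC | intermediate
21 | 2,6-dimethoxy-1,4-benzoquinone | COC1=CC(=O)C=C(OC)C1=O | starting material
22 | 2-hydroxy-6-methoxy-1,4-benzoquinone | COC1=CC(=O)C=C(O)C1=O | intermediate
23 | 3-methylbut-2-enal | CC(C)=CC=O | starting material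
24 | 7-methoxy-2,2-dimethyl-2H-chromene-5,8-dione | COC1=CC(=O)C2=C(OC(C)(C)C=C2)C1=O | intermediate
25 | tributyl(3-methylbut-2-en-1-yl)stannane | CCCC[Sn](CCCC)(CCCC)CC=C(C)C | starting material
26 | 7-methoxy-2,2-dimethyl-6-(3-methylbut-2-en-1-yl)-2H-chromene-5,8-diol | COc1c(CC=C(C)C)c(O)c2C=CC(C)(C)Oc2c1O | intermediate (not isolated)
27 | 7-methoxy-2,2-dimethyl-6-(3-methylbut-2-en-1-yl)-2H-chromene-5,8-dione | COC1=C(CC=C(C)C)C(=O)C2=C(OC(C)(C)C=C2)C1=O | intermediate
28 | 7-hydroxy-2,2-dimethyl-6-(3-methylbut-2-en-1-yl)-2H-chromene-5,8-dione | OC1=C(CC=C(C)C)C(=O)C2=C(OC(C)(C)C=C2)C1=O | intermediate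
29 | acid chloride of 20 | ClC(=O)C1=C[C@]2(O[Si](CC)(CC)CC)C[C@H]3C(C)(C)O[C@@](CC=C(C)C)(C2=O)[C@@]13O[Si](CC)(CC)CC | intermediate (not isolated)
30 | quinonyl ester: acid 20 esterified on the C7 oxygen of 28, both bridgehead oxygens as triethylsilyl ethers | CC(C)=CCC1=C(OC(=O)C2=C[C@]3(O[Si](CC)(CC)CC)C[C@H]4C(C)(C)O[C@@](CC=C(C)C)(C3=O)[C@@]24O[Si](CC)(CC)CC)C(=O)C2=C(C=CC(C)(C)O2)C1=O | intermediate
31 | seco diol: 30 with both bridgehead hydroxyls free, same spatial arrangement | CC(C)=CCC1=C(OC(=O)C2=C[C@]3(O)C[C@H]4C(C)(C)O[C@@](CC=C(C)C)(C3=O)[C@@]24O)C(=O)C2=C(C=CC(C)(C)O2)C1=O | intermediate (not isolated)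
32 | CNP0222516.1: cage carbinol bridgehead (R), ring-fusion CH (S), prenylated ether carbon (R), ketal-bearing bridgehead (S), spiro carbon (S), CH-prenyl (S) | CC(C)=CC[C@H]1C(=O)C2=C(OC(C)(C)C=C2)C(=O)[C@@]12OC(=O)C1=C[C@]3(O)C[C@H]4C(C)(C)O[C@@](CC=C(C)C)(C3=O)[C@@]14O2 | target

**Step count and risks**

Total: 17 steps. Longest linear sequence: 13 steps (steps 1–11, 16, 17); the quinone branch is steps 12–15.

Steps most likely to fail:

1. Step 17 (proposed method). The closure may stall at the seco stage, may drain away by β-elimination of the carboxylate from the intermediate enol to an alkoxyquinone acid, or may form the spiro centre with poor facial selectivity. Fallback, from 20 to 32: acid 20 is desilylated with HF·pyridine to the dihydroxy acid F1, which is condensed with the methyl vinylogous ester 27 under camphorsulfonic acid catalysis over 5 Å molecular sieves to take up methanol. This is the acid-catalysed acetal exchange by which β-hydroxy acids and enol ethers give 1,3-dioxan-4-ones; both C–O bonds are made under one set of equilibrating acidic conditions and no activated ester is involved. It should deliver 32 directly.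

2. Step 4. Proton transfer to the basic radical anion or dianion may tautomerise the enedione to the aromatic hydroquinone (losing the stereocentre), or O-silylation may be incomplete. Fallback, from 5 to 10: zinc dust, Me3SiCl and pyridine in THF at 0 °C (classical non-basic reductive silylation) should give the bis(trimethylsilyl) dienol ether F2. Cycloaddition with 8 as in step 5 gives the cycloadduct F3, and aqueous acid, which also removes both labile trimethylsilyl ethers, gives the keto diol F4. Et3SiOTf and 2,6-lutidine then silylate both bridgehead hydroxyls and the route is rejoined at 10.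

3. Step 7. Ionisation and elimination of the hindered tertiary alcohol, or acid-induced loss of a bridgehead silyl ether, may outpace O-allylation. Fallback, from 9 to 13: the cycloadduct 9 is isolated by leaving out the acid treatment in step 5. Mukaiyama hydration (Co(acac)2, PhSiH3, O2) gives the tertiary alcohol F5, which has no enolisable carbonyl. Williamson etherification (NaH, allyl bromide, Bu4NI, THF/DMF, 0 °C) then gives the allyl ether F6, and dilute HCl in THF hydrolyses the enol ether to rejoin the route at 13.

**Further compounds**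

F1 | step 17 | dihydroxy cage acid (20 without silyl groups) | OC(=O)C1=C[C@]2(O)C[C@H]3C(C)(C)O[C@@](CC=C(C)C)(C2=O)[C@@]13O
F2 | step 4 | (5S)-2-methoxy-5-(prop-1-en-2-yl)-1,4-bis(trimethylsilyloxy)cyclohexa-1,3-diene | C1[C@@H](C(C)=C)C(O[Si](C)(C)C)=CC(OC)=C1O[Si](C)(C)C
F3 | step 4 | bis(trimethylsilyl) analogue of cycloadduct 9 | COC(=O)C1=C[C@]2(O[Si](C)(C)C)C[C@@H](C(C)=C)[C@@]1(O[Si](C)(C)C)C=C2OC
F4 | step 4 | methyl 1,4-dihydroxy-5-oxo-7-(prop-1-en-2-yl)bicyclo[2.2.2]oct-2-ene-2-carboxylate (configuration as in 10) | COC(=O)C1=C[C@]2(O)C[C@@H](C(C)=C)[C@@]1(O)CC2=O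
F5 | step 7 | 7-(2-hydroxypropan-2-yl) analogue of cycloadduct 9 | COC(=O)C1=C[C@]2(O[Si](CC)(CC)CC)C[C@@H](C(C)(C)O)[C@@]1(O[Si](CC)(CC)CC)C=C2OC
F6 | step 7 | 7-[2-(allyloxy)propan-2-yl] analogue of cycloadduct 9 | COC(=O)C1=C[C@]2(O[Si](CC)(CC)CC)C[C@@H](C(C)(C)OCC=C)[C@@]1(O[Si](CC)(CC)CC)C=C2OC
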